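**Plan**

1. Retrosynthetic cuts: the tiglate C–O bond (alkannin 17 + tiglic acid 18); C2=C3 of the quinone ring (ring A: C1, C2, C3, C4, C4a, C8a) after C1 and C4 are taken down to carbinols; C1–C2 and C3–C4 (to a C2v-symmetric 3,6-dioxygenated phthalaldehyde, a 2-lithioallyl silyl ether and vinylmagnesium bromide); C1′–C2′ and C3′=C4′ of the side chain (2-bromoacrolein, an allylborane, 2-methyl-2-butene).
2. Enabling feature: C2=C3 is the only non-aromatic ring olefin, it lies between C1 and C4, which sit on the neighbouring carbons C8a and C4a of the symmetric benzenoid ring B, and C2 bears the allylic carbinol C1′. At the 1,4-diol oxidation level C2=C3 is therefore the ring-closing-metathesis olefin of two vinyl carbinol arms, the branched arm being a 2-metallated allylic alcohol.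
3. Forward order: bromide 7 (steps 1–4) and dialdehyde 11 (steps 5–6) are joined with vinylmagnesium bromide in one flask through a temporary lactolate ring (step 7); metathesis closes ring A (step 8); oxidation removes the two helper carbinols and places the quinone on the ring that carries the side chain (step 9); acid unmasks the naphthazarin (step 10); esterification ends the route (step 11).
4. Stereochemistry: C1′ (S) is set once by reagent-controlled allylboration (isopinocampheyl groups from (+)-α-pinene) and is not ionised or enolised afterwards; the E ester olefin comes with tiglic acid; the C1/C4 carbinols are uncontrolled and temporary.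

Key step: step 8

Remark: the target is the tiglate of alkannin (S at C1′); the naphthazarin core is a pair of rapidly interconverting tautomers, so no step is needed to place the quinone carbonyls on the ring as drawn.

**Route**

Step 1
Reactants: 1 acrolein
Product: 3 2-bromoacrolein, via 2,3-dibromopropanal 2 (not isolated)
Conditions: Br2 (1.0 equiv), CH2Cl2, −78 → 0 °C; then Et3N (1.05 equiv), 0 °C; distilled and used at once
Reagents that add atoms: bromine, BrBr
Why: Bromine adds across the olefin and triethylamine then removes HBr by E1cB loss of the acidic α-proton and the β-bromide (bromination–dehydrobromination), which leaves the α-bromo enal.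

Step 2
Reactants: 3 2-bromoacrolein
Product: 5 (S)-2-bromohexa-1,5-dien-3-ol, via borinate ester 4 (not isolated)
Conditions: B-allyldiisopinocampheylborane made from (+)-α-pinene (1.1 equiv, pentane solution), Et2O, −100 → −78 °C; then 3 M aq NaOH, 30 % H2O2, 0 °C → rt
Reagents that add atoms: B-allyldiisopinocampheylborane (isopinocampheyl groups from (+)-α-pinene), C=CCB([C@@H]1C[C@@H]2C[C@H]([C@H]1C)C2(C)C)[C@@H]1C[C@@H]2C[C@H]([C@H]1C)C2(C)C
Why: Brown asymmetric allylboration through a closed chair six-membered transition state; this reagent should deliver allyl to the same aldehyde face as with benzaldehyde (S carbinol), and because 1-bromovinyl outranks allyl as phenyl does, C1′ should result as S.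

Step 3
Reactants: 5 (S)-2-bromohexa-1,5-dien-3-ol
Product: 6 (S)-[(2-bromohexa-1,5-dien-3-yl)oxy](tert-butyl)dimethylsilane
Conditions: TBSCl, imidazole, DMF, 0 °C → rt
Reagents that add atoms: tert-butyldimethylsilyl chloride, CC(C)(C)[Si](C)(C)Cl
Why: Imidazole-promoted silylation of the secondary alcohol gives an ether that should withstand the lithiation, metathesis and oxidation steps and does not touch the stereocentre.

Step 4
Reactants: 6 (S)-[(2-bromohexa-1,5-dien-3-yl)oxy](tert-butyl)dimethylsilane
Product: 7 (S)-[(2-bromo-6-methylhepta-1,5-dien-3-yl)oxy](tert-butyl)dimethylsilane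
Conditions: second-generation Grubbs catalyst (3 mol %), 2-methyl-2-butene (solvent), 35 °C
Reagents that add atoms: 2-methyl-2-butene, CC=C(C)C
Why: Olefin cross-metathesis of the monosubstituted terminal olefin with excess 2-methyl-2-butene transfers an isopropylidene group (allyl to prenyl), while the 1-bromovinyl group, a poor metathesis partner, should stay intact.

Step 5
Reactants: 8 2,3-dicyanohydroquinone
Product: 9 3,6-bis(methoxymethoxy)phthalonitrile
Conditions: MOMCl (2.5 equiv), i-Pr2NEt, DMF, 0 °C → rt
Reagents that add atoms: chloromethyl methyl ether, COCCl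
Why: O-Alkylation of the two acidic cyanophenols (Williamson-type acetal formation) masks both phenols as MOM ethers that are stable to hydride and organometallic reagents.

Step 6
Reactants: 9 3,6-bis(methoxymethoxy)phthalonitrile
Product: 11 3,6-bis(methoxymethoxy)phthalaldehyde, via bis(aluminium aldimine) 10 (not isolated)
Conditions: i-Bu2AlH (2.4 equiv), toluene, −78 → −20 °C; then 1 M aq HCl, 0 °C, 20 min
Reagents that add atoms: water, O
Why: Partial nitrile reduction, in which one hydride transfer per nitrile stops at the N-aluminio aldimine at low temperature, followed by brief cold acid hydrolysis of both imines, should give the dialdehyde without cleaving the aryl MOM ethers.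

Step 7
Reactants: 7 (S)-[(2-bromo-6-methylhepta-1,5-dien-3-yl)oxy](tert-butyl)dimethylsilane; 11 3,6-bis(methoxymethoxy)phthalaldehyde
Product: 14 (3S)-3-(tert-butyldimethylsilyloxy)-1-[2-(1-hydroxyprop-2-en-1-yl)-3,6-bis(methoxymethoxy)phenyl]-6-methyl-2-methylidenehept-5-en-1-ol (diastereomer mixture at the two free carbinols), via vinyllithium 12 (not isolated), via lithium lactolate 13 (not isolated)
Conditions: 7 (1.05 equiv), t-BuLi (2.1 equiv), Et2O, −78 °C; added to 11 (1.0 equiv), THF, −78 °C; then CH2=CHMgBr (3 equiv), −78 → 0 °C; aq NH4Cl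
Reagents that add atoms: vinylmagnesium bromide, C=C[Mg]Br
Why: Bromine–lithium exchange gives the 2-lithioallyl silyl ether, whose 1,2-addition to one formyl group of the symmetric dialdehyde generates an alkoxide that closes onto the neighbouring formyl group as a five-membered lactolate (a temporary ring that holds back a second addition), and excess vinyl Grignard then opens the lactolate and adds to the released aldehyde (sequential carbonyl additions); the two new carbinols are formed without control because both are oxidised later.

Step 8
Reactants: 14 the diol from step 7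
Product: 15 2-[(1S)-1-(tert-butyldimethylsilyloxy)-4-methylpent-3-en-1-yl]-5,8-bis(methoxymethoxy)-1,4-dihydronaphthalene-1,4-diol (diastereomer mixture at C1 and C4)
Conditions: second-generation Grubbs catalyst (5 mol %), 1,4-benzoquinone (10 mol %), CH2Cl2 (0.005 M), 40 °C, argon sparge
Reagents that add atoms: none
Why: The ruthenium alkylidene should first exchange onto the unhindered monosubstituted vinyl carbinol (C3 arm), then undergo intramolecular [2+2] cycloaddition with the 1,1-disubstituted olefin at C2 and cycloreversion, which forms C2=C3 and expels ethylene. The closest known reaction type is ring-closing metathesis of 1,2-bis(1-hydroxyallyl)arenes to 1,4-dihydronaphthalene-1,4-diols, which is helped by the allylic hydroxyl groups. Ring A (C1–C2–C3–C4–C4a–C8a) is closed as a six-membered carbocycle with both olefin carbons endocyclic, the two arms being held side by side on C8a and C4a. No stereocentre is created; the C1/C4 carbinol mixture is irrelevant and C1′ is untouched under these neutral conditions. The step needs site selectivity among three olefins: the trisubstituted prenyl olefin initiates slowly and could only close a cyclobutene or a nine-membered ring, so it should remain a spectator, while high dilution suppresses dimerisation and 1,4-benzoquinone suppresses hydride-mediated isomerisation of the vinyl carbinol.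

Step 9
Reactants: 15 the ene-diol from step 8
Product: 16 2-[(1S)-1-(tert-butyldimethylsilyloxy)-4-methylpent-3-en-1-yl]-5,8-bis(methoxymethoxy)naphthalene-1,4-dione
Conditions: Dess–Martin periodinane (3 equiv), NaHCO3, CH2Cl2, 0 °C → rt (crude 15 used directly)
Reagents that add atoms: none
Why: Dess–Martin oxidation of the two doubly activated (benzylic and allylic) carbinols, either directly or through the naphthalene-1,4-diol tautomer of the mono-oxidised intermediate, should end at the 1,4-quinone, which erases the two temporary stereocentres.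

Step 10
Reactants: 16 the protected quinone from step 9
Product: 17 alkannin, 5,8-dihydroxy-2-[(1S)-1-hydroxy-4-methylpent-3-en-1-yl]naphthalene-1,4-dione
Conditions: 2 M aq HCl–THF (1:4), 0 °C → rt, argon, dark
Reagents that add atoms: none
Why: Acid-catalysed acetal hydrolysis of the two aryl MOM ethers (assisted by the peri carbonyl groups) and solvolysis of the silyl ether in one operation should release the hydrogen-bonded naphthazarin; no bond to C1′ is broken.

Step 11
Reactants: 17 alkannin; 18 tiglic acid, (E)-2-methylbut-2-enoic acid
Product: 19 (1S)-1-(5,8-dihydroxy-1,4-dioxo-1,4-dihydronaphthalen-2-yl)-4-methylpent-3-en-1-yl (E)-2-methylbut-2-enoate (target)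
Conditions: DCC (1.2 equiv), DMAP (0.1 equiv), CH2Cl2, 0 °C → rt
Reagents that add atoms: none
Why: Steglich esterification should acylate only the side-chain carbinol, because both phenols are locked in hydrogen bonds to the quinone carbonyls; the C1′–O bond is not broken, so S is retained, and the E olefin comes with tiglic acid.

**Compound list**

1 | acrolein | C=CC=O | starting material
2 | 2,3-dibromopropanal (racemic) | O=CC(Br)CBr | intermediate
3 | 2-bromoacrolein | C=C(Br)C=O | intermediate
4 | (3S)-2-bromohexa-1,5-dien-3-yl diisopinocampheylborinate (isopinocampheyl groups from (+)-α-pinene) | C=CC[C@H](OB([C@@H]1C[C@@H]2C[C@H]([C@H]1C)C2(C)C)[C@@H]1C[C@@H]2C[C@H]([C@H]1C)C2(C)C)C(Br)=C | intermediate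
5 | (S)-2-bromohexa-1,5-dien-3-ol | O[C@@H](CC=C)C(Br)=C | intermediate
6 | (S)-[(2-bromohexa-1,5-dien-3-yl)oxy](tert-butyl)dimethylsilane | CC(C)(C)[Si](C)(C)O[C@@H](CC=C)C(Br)=C | intermediate
7 | (S)-[(2-bromo-6-methylhepta-1,5-dien-3-yl)oxy](tert-butyl)dimethylsilane | CC(C)(C)[Si](C)(C)O[C@@H](CC=C(C)C)C(Br)=C | intermediate
8 | 2,3-dicyanohydroquinone (3,6-dihydroxyphthalonitrile) | N#Cc1c(O)ccc(O)c1C#N | starting material
9 | 3,6-bis(methoxymethoxy)phthalonitrile | N#Cc1c(OCOC)ccc(OCOC)c1C#N | intermediate
10 | 1,1′-[3,6-bis(methoxymethoxy)-1,2-phenylene]bis[N-(diisobutylaluminio)methanimine] | CC(C)C[Al](CC(C)C)N=Cc1c(OCOC)ccc(OCOC)c1C=N[Al](CC(C)C)CC(C)C | intermediate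
11 | 3,6-bis(methoxymethoxy)phthalaldehyde | O=Cc1c(OCOC)ccc(OCOC)c1C=O | intermediate
12 | [(3S)-3-(tert-butyldimethylsilyloxy)-6-methylhepta-1,5-dien-2-yl]lithium | CC(C)(C)[Si](C)(C)O[C@@H](CC=C(C)C)C([Li])=C | intermediate
13 | lithium 3-[(3S)-3-(tert-butyldimethylsilyloxy)-6-methylhepta-1,5-dien-2-yl]-4,7-bis(methoxymethoxy)-1,3-dihydroisobenzofuran-1-olate (mixture at the two ring carbons) | CC(C)(C)[Si](C)(C)O[C@@H](CC=C(C)C)C(=C)C1OC(O[Li])c2c(OCOC)ccc(OCOC)c21 | intermediate
14 | (3S)-3-(tert-butyldimethylsilyloxy)-1-[2-(1-hydroxyprop-2-en-1-yl)-3,6-bis(methoxymethoxy)phenyl]-6-methyl-2-methylidenehept-5-en-1-ol (mixture at the two free carbinols) | CC(C)(C)[Si](C)(C)O[C@@H](CC=C(C)C)C(=C)C(O)c1c(OCOC)ccc(OCOC)c1C(O)C=C | intermediate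
15 | 2-[(1S)-1-(tert-butyldimethylsilyloxy)-4-methylpent-3-en-1-yl]-5,8-bis(methoxymethoxy)-1,4-dihydronaphthalene-1,4-diol (mixture at C1 and C4) | CC(C)(C)[Si](C)(C)O[C@@H](CC=C(C)C)C1=CC(O)c2c(OCOC)ccc(OCOC)c2C1O | intermediate
16 | 2-[(1S)-1-(tert-butyldimethylsilyloxy)-4-methylpent-3-en-1-yl]-5,8-bis(methoxymethoxy)naphthalene-1,4-dione | CC(C)(C)[Si](C)(C)O[C@@H](CC=C(C)C)C1=CC(=O)c2c(OCOC)ccc(OCOC)c2C1=O | intermediate
17 | alkannin, 5,8-dihydroxy-2-[(1S)-1-hydroxy-4-methylpent-3-en-1-yl]naphthalene-1,4-dione | O[C@@H](CC=C(C)C)C1=CC(=O)c2c(O)ccc(O)c2C1=O | intermediate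
18 | tiglic acid, (E)-2-methylbut-2-enoic acid | C/C=C(\C)C(=O)O | starting material
19 | (1S)-1-(5,8-dihydroxy-1,4-dioxo-1,4-dihydronaphthalen-2-yl)-4-methylpent-3-en-1-yl (E)-2-methylbut-2-enoate | C/C=C(\C)C(=O)O[C@@H](CC=C(C)C)C1=CC(=O)c2c(O)ccc(O)c2C1=O | target

**Step count and risks**

Total steps: 11. Longest linear sequence: 9 (steps 1–4, then 7–11).

Steps most likely to fail:

Step 8. Ring closure onto the hindered 1,1-disubstituted olefin may be slow enough that alcohol-centred side reactions take over: hydride-mediated isomerisation of the vinyl carbinol to an ethyl ketone, or ionisation and loss of water from the electron-rich bis-benzylic diol towards a naphthol. The fallback changes the oxidation level at which the ring is closed. It sets out from diol 14, which is oxidised first (Dess–Martin periodinane, NaHCO3, CH2Cl2) to the bis(vinyl ketone) (3S)-3-(tert-butyldimethylsilyloxy)-6-methyl-2-methylidene-1-[3,6-bis(methoxymethoxy)-2-(prop-2-enoyl)phenyl]hept-5-en-1-one F1. Enone–enone ring-closing metathesis of F1 (second-generation Hoveyda–Grubbs catalyst, toluene, 80 °C, high dilution) should then form C2=C3 at the quinone level. The route is rejoined at quinone 16 and step 9 is dropped. This closure is the more demanding metathesis, but no carbinol is present to isomerise or ionise.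

Step 7. The lithium reagent may add twice to the dialdehyde before the lactolate closes, and hydride transfer within the lactolate (Tishchenko-type) may lead towards a phthalide. The fallback sets out from dialdehyde 11 and bromide 7 and replaces the one-flask organolithium union by a stepwise chromium-mediated one. Dialdehyde 11 is treated with one equivalent of vinylmagnesium bromide (THF, −78 °C) and the mono-adduct is isolated as the lactol 4,7-bis(methoxymethoxy)-3-vinyl-1,3-dihydroisobenzofuran-1-ol F2. Nozaki–Hiyama–Kishi coupling of bromide 7 with the open hydroxy-aldehyde form of F2 (CrCl2 in excess, NiCl2 catalytic, DMSO, rt) should then give diol 14, where the route is rejoined.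

Step 10. With the side-chain hydroxyl free, acid may trigger attack of that hydroxyl on the protonated trisubstituted olefin (closure to a dimethyltetrahydrofuran) or ionisation at C1′ with loss of configuration. The fallback sets out from quinone 16 and esterifies before the phenols are unmasked. HF·pyridine (pyridine, THF, 0 °C) removes only the silyl ether and gives 2-[(1S)-1-hydroxy-4-methylpent-3-en-1-yl]-5,8-bis(methoxymethoxy)naphthalene-1,4-dione F3. Steglich esterification with tiglic acid 18 (DCC, DMAP, CH2Cl2) gives (1S)-1-[5,8-bis(methoxymethoxy)-1,4-dioxo-1,4-dihydronaphthalen-2-yl]-4-methylpent-3-en-1-yl (E)-2-methylbut-2-enoate F4. Brief MOM hydrolysis of F4 (dilute HCl, THF/i-PrOH, 0 °C), with no free carbinol present, should then give target 19 directly.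

**Further compounds**

F1 | step 8 | (3S)-3-(tert-butyldimethylsilyloxy)-6-methyl-2-methylidene-1-[3,6-bis(methoxymethoxy)-2-(prop-2-enoyl)phenyl]hept-5-en-1-one | CC(C)(C)[Si](C)(C)O[C@@H](CC=C(C)C)C(=C)C(=O)c1c(OCOC)ccc(OCOC)c1C(=O)C=C
F2 | step 7 | 4,7-bis(methoxymethoxy)-3-vinyl-1,3-dihydroisobenzofuran-1-ol (diastereomer mixture) | C=CC1OC(O)c2c(OCOC)ccc(OCOC)c21
F3 | step 10 | 2-[(1S)-1-hydroxy-4-methylpent-3-en-1-yl]-5,8-bis(methoxymethoxy)naphthalene-1,4-dione | O[C@@H](CC=C(C)C)C1=CC(=O)c2c(OCOC)ccc(OCOC)c2C1=O
F4 | step 10 | (1S)-1-[5,8-bis(methoxymethoxy)-1,4-dioxo-1,4-dihydronaphthalen-2-yl]-4-methylpent-3-en-1-yl (E)-2-methylbut-2-enoate | C/C=C(\C)C(=O)O[C@@H](CC=C(C)C)C1=CC(=O)c2c(OCOC)ccc(OCOC)c2C1=O
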